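**Retrosynthetic overview**
1. Target 25 ⇐ (E,E)-diene angelate 24 by double epoxidation; 24 ⇐ dienol 21 + angelic acid 22; 21 ⇐ dienone 17 by C6 reduction and α-methylenation.
2. The ten-membered ring of 17 ⇐ eudesmane-type decalin enone tosylate 15 by ring expansion: a borylation-triggered 1,4-fragmentation cleaves the C5–C10 ring-fusion bond and forms both E-alkenes.
3. 15 ⇐ alkenyl triflate/aldehyde 13 (ring B closed at C5–C6, then oxidation); lactone and C7/C8 of 13 ⇐ aldehyde 9 + methyl 4-oxobutanoate 10 (proline cross-aldol).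
4. 9 ⇐ cyclohexane-1,3-dione 1 (methylation, allylation with 3, enzymatic desymmetrisation, tosylation, methylation, triflation, ozonolysis).
5. Ring order: ring A (from 1) → γ-lactone → ring B → ten-membered ring by expansion → two epoxides.

Assumption: locants C1–C15 are eudesmane/germacrane numbers (C14 = methyl on C10, C15 = methyl on C4, lactone C12–O–C8; β = face of the C14 methyl), and a ketoreductase with the selectivity needed in step 3 is available from a commercial screening panel.

**Route**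

Step 1
Reactants: 1 cyclohexane-1,3-dione
Product: 2 2-methylcyclohexane-1,3-dione
Conditions: MeI, KOH, H2O/MeOH, 65 °C
Reagents that add atoms: iodomethane CI
Why: C-alkylation of the doubly activated C2 enolate of the cyclic 1,3-diketone (enolate alkylation); no stereocentre is formed.

Step 2
Reactants: 2 2-methylcyclohexane-1,3-dione; 3 allyl bromide
Product: 4 2-allyl-2-methylcyclohexane-1,3-dione
Conditions: NaOH (1 M aq.), Bu4NI (cat.), rt
Reagents that add atoms: none
Why: Second C-alkylation of the 2-substituted 1,3-diketone enolate with a reactive allylic halide in water gives the quaternary carbon (future C10), still prochiral.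

Step 3
Reactants: 4 2-allyl-2-methylcyclohexane-1,3-dione
Product: 5 (2S,3R)-2-allyl-3-hydroxy-2-methylcyclohexan-1-one
Conditions: ketoreductase (panel hit), NADP+ (cat.), 2-propanol, phosphate buffer pH 7/DMSO, 30 °C
Reagents that add atoms: none
Why: Enzymatic desymmetrising ketone reduction; the enzyme selects one of the two enantiotopic carbonyls and one face, which sets the quaternary centre (C10) and the carbinol (C1) with OH cis to the methyl group.

Step 4
Reactants: 5 (2S,3R)-2-allyl-3-hydroxy-2-methylcyclohexan-1-one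
Product: 6 (1R,2S)-2-allyl-2-methyl-3-oxocyclohexyl 4-methylbenzenesulfonate
Conditions: TsCl, pyridine, DMAP (cat.), 40 °C
Reagents that add atoms: 4-methylbenzenesulfonyl chloride Cc1ccc(S(=O)(=O)Cl)cc1
Why: O-sulfonylation with retention installs the later leaving group; the quaternary neighbour blocks elimination towards the ketone and the free β-hydroxy ketone (retro-aldol risk) is masked.

Step 5
Reactants: 6 (1R,2S)-2-allyl-2-methyl-3-oxocyclohexyl 4-methylbenzenesulfonate
Product: 7 (1R,2S)-2-allyl-2,4-dimethyl-3-oxocyclohexyl 4-methylbenzenesulfonate (both C4 epimers)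
Conditions: LiN(iPr)2, THF, −78 °C; MeI, −78 to −20 °C
Reagents that add atoms: iodomethane CI
Why: Kinetic enolate alkylation at the only enolisable position (C4) brings in C15; the C4 configuration does not matter because C4 becomes sp2 in step 6.

Step 6
Reactants: 7 (1R,2S)-2-allyl-2,4-dimethyl-3-oxocyclohexyl 4-methylbenzenesulfonate (both C4 epimers)
Product: 8 (1R,2S)-2-allyl-2,4-dimethyl-3-(trifluoromethylsulfonyloxy)cyclohex-3-en-1-yl 4-methylbenzenesulfonate
Conditions: KN(SiMe3)2, THF, −78 °C; PhNTf2, −78 to 0 °C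
Reagents that add atoms: N-phenylbis(trifluoromethanesulfonimide) O=S(=O)(N(c1ccccc1)S(=O)(=O)C(F)(F)F)C(F)(F)F
Why: Enolate O-triflation; only C4 carries an α-hydrogen, so the tetrasubstituted enol triflate C5(OTf)=C4(CH3) forms regiospecifically.

Step 7
Reactants: 8 (1R,2S)-2-allyl-2,4-dimethyl-3-(trifluoromethylsulfonyloxy)cyclohex-3-en-1-yl 4-methylbenzenesulfonate
Product: 9 (1R,2S)-2,4-dimethyl-2-(2-oxoethyl)-3-(trifluoromethylsulfonyloxy)cyclohex-3-en-1-yl 4-methylbenzenesulfonate
Conditions: O3, CH2Cl2, −78 °C; then PPh3, −78 °C to rt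
Reagents that add atoms: ozone [O-][O+]=O
Why: Ozonolysis with reductive work-up, chemoselective for the electron-rich terminal alkene over the electron-poor enol triflate, gives the C8 aldehyde.

Step 8
Reactants: 9 (1R,2S)-2,4-dimethyl-2-(2-oxoethyl)-3-(trifluoromethylsulfonyloxy)cyclohex-3-en-1-yl 4-methylbenzenesulfonate; 10 methyl 4-oxobutanoate
Product: 13 trans-lactone aldehyde (trans-4-formyl-γ-butyrolactone carrying the ring A methyl group at C5 of the lactone; 7αH 8βH), via anti-aldol adduct 11 (not isolated), via cis-lactone aldehyde 12 (not isolated)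
Conditions: L-proline (20 mol %), DMF, 4 °C, 10 added over 24 h; then camphorsulfonic acid (10 mol %), CH2Cl2, rt
Reagents that add atoms: none
Why: Proline enamine cross-aldol (donor 10, hindered neopentyl-type acceptor 9) sets C8 (S) by the catalyst; acid then closes the γ-lactone and, through the enol of the formyl group, epimerises C7 from the first-formed cis lactone to the more stable trans lactone.

Step 9
Reactants: 13 trans-lactone aldehyde
Product: 14 6-hydroxy-1β-tosyloxy-eudesm-4-en-12,8α-olide (7αH 8βH 10β-methyl; both C6 epimers)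
Conditions: CrCl2 (6 equiv), NiCl2 (2 mol %), DMF, 0.01 M, rt
Reagents that add atoms: none
Why: Intramolecular Nozaki–Hiyama–Kishi coupling (zerovalent nickel inserts into the alkenyl triflate, transmetalation to chromium, addition to the aldehyde) closes six-membered ring B at C5–C6; the C6 configuration is erased in step 10.

Step 10
Reactants: 14 6-hydroxy-1β-tosyloxy-eudesm-4-en-12,8α-olide
Product: 15 6-oxo-1β-tosyloxy-eudesm-4-en-12,8α-olide
Conditions: Dess–Martin periodinane, NaHCO3, CH2Cl2, 0 °C to rt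
Reagents that add atoms: none
Why: Buffered Dess–Martin oxidation of the allylic alcohol gives the s-cis tetrasubstituted enone without touching the tosylate, the lactone or C7.

Step 11
Reactants: 15 6-oxo-1β-tosyloxy-eudesm-4-en-12,8α-olide
Product: 17 (1(10)E,4E)-6-oxogermacra-1(10),4-dien-12,8α-olide, via β-boryl ketone 16 (not isolated)
Conditions: CuCl(IMes) (10 mol %; IMes = 1,3-dimesitylimidazol-2-ylidene), NaOtBu (10 mol %), B2pin2 (1.3 equiv), MeOH (2 equiv), THF, rt; then CsF (3 equiv), MeCN, 45 °C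
Reagents that add atoms: bis(pinacolato)diboron CC1(C)OB(B2OC(C)(C)C(C)(C)O2)OC1(C)C (its boron stays only in 16)
Why: Proposed new method: copper-catalysed borylative ring expansion, in which boryl-copper adds to C4 of the enone from the α-face (anti to the C10 methyl) and C5 is protonated from the α-face to give trans-fused 16, whose equatorial C4–B and C1–OTs bonds are both antiperiplanar to the C5–C10 bond, so that fluoride ate-complex formation at boron drives a concerted 1,4-fragmentation (Grob type) that cleaves C5–C10, expels tosylate and forms both alkenes stereospecifically as E, helped by enone formation and relief of the 1,3-diaxial methyl/methyl strain; the closest known reactions are copper-catalysed conjugate borylation of β,β-disubstituted enones and the Marshall hydroboration/alkoxide fragmentation of decalyl sulfonates to cyclodeca-1,5-dienes.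

Step 12
Reactants: 17 (1(10)E,4E)-6-oxogermacra-1(10),4-dien-12,8α-olide
Product: 18 (1(10)E,4E)-6α-hydroxygermacra-1(10),4-dien-12,8α-olide
Conditions: (R)-2-methyl-CBS-oxazaborolidine (0.5 equiv), catecholborane, toluene, −78 °C
Reagents that add atoms: none
Why: Corey–Bakshi–Shibata 1,2-reduction of the enone; with the alkenyl arm as the large group the (R)-catalyst delivers hydride to give the 6α-alcohol, and catecholborane at low temperature leaves the alkenes and lactone alone.

Step 13
Reactants: 18 (1(10)E,4E)-6α-hydroxygermacra-1(10),4-dien-12,8α-olide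
Product: 21 (1(10)E,4E)-6α-hydroxygermacra-1(10),4,11(13)-trien-12,8α-olide, via Mannich base 19 (not isolated), via ammonium iodide 20 (not isolated)
Conditions: LiN(iPr)2 (2.3 equiv), THF, −78 °C (18 added to the base); CH2=NMe2+ I−; aqueous quench at −78 °C; then MeI, MeOH, rt; then NaHCO3, CH2Cl2/H2O
Reagents that add atoms: N,N-dimethylmethyleneiminium iodide C=[N+](C)C.[I-]; iodomethane CI (its methyl stays only in 20)
Why: α-Methylenation of the lactone by Mannich reaction of its enolate (formed as the dianion, inverse addition so the lactone is enolised before the C6 alkoxide can transacylate), N-methylation and E1cB elimination of trimethylamine.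

Step 14
Reactants: 21 (1(10)E,4E)-6α-hydroxygermacra-1(10),4,11(13)-trien-12,8α-olide; 22 angelic acid ((Z)-2-methylbut-2-enoic acid)
Product: 24 (1(10)E,4E)-6α-angeloyloxygermacra-1(10),4,11(13)-trien-12,8α-olide, via mixed anhydride 23 (not isolated)
Conditions: 22, 2,4,6-trichlorobenzoyl chloride, Et3N, toluene, rt; then 21, toluene, 75 °C
Reagents that add atoms: 2,4,6-trichlorobenzoyl chloride O=C(Cl)c1c(Cl)cc(Cl)cc1Cl (its atoms stay only in 23)
Why: Yamaguchi-type esterification through the mixed anhydride, run without a nucleophilic catalyst so the Z (angelate) geometry is kept; C6 retains its configuration.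

Step 15
Reactants: 24 (1(10)E,4E)-6α-angeloyloxygermacra-1(10),4,11(13)-trien-12,8α-olide
Product: 25 (1β,10α:4α,5β)-diepoxy-6α-angeloyloxygermacr-11(13)-en-12,8α-olide (1R,4R,5R,6S,7R,8S,10R; target)
Conditions: mCPBA (2.3 equiv), NaHCO3, CH2Cl2, 0 °C
Reagents that add atoms: 3-chloroperoxybenzoic acid O=C(OO)c1cccc(Cl)c1
Why: Prilezhaev epoxidation, chemoselective for the two electron-rich trisubstituted ring alkenes over the acrylate-type alkenes; each E-alkene gives a trans-epoxide, and attack on the outer faces of the crossed diene conformer with both methyl groups syn (the usual course for E,E-germacranolides) gives the 1β,10α and 4α,5β epoxides.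

**Compound list**
1 | cyclohexane-1,3-dione | O=C1CCCC(=O)C1 | starting material
2 | 2-methylcyclohexane-1,3-dione | CC1C(=O)CCCC1=O | intermediate
3 | allyl bromide | C=CCBr | starting material
4 | 2-allyl-2-methylcyclohexane-1,3-dione | C=CCC1(C)C(=O)CCCC1=O | intermediate
5 | (2S,3R)-2-allyl-3-hydroxy-2-methylcyclohexan-1-one (OH cis to methyl) | C=CC[C@]1(C)C(=O)CCC[C@H]1O | intermediate
6 | (1R,2S)-2-allyl-2-methyl-3-oxocyclohexyl 4-methylbenzenesulfonate | C=CC[C@]1(C)C(=O)CCC[C@H]1OS(=O)(=O)c1ccc(C)cc1 | intermediate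
7 | (1R,2S)-2-allyl-2,4-dimethyl-3-oxocyclohexyl 4-methylbenzenesulfonate (C4 epimer mixture, C4 left undefined) | C=CC[C@]1(C)C(=O)C(C)CC[C@H]1OS(=O)(=O)c1ccc(C)cc1 | intermediate
8 | (1R,2S)-2-allyl-2,4-dimethyl-3-(trifluoromethylsulfonyloxy)cyclohex-3-en-1-yl 4-methylbenzenesulfonate | C=CC[C@]1(C)C(OS(=O)(=O)C(F)(F)F)=C(C)CC[C@H]1OS(=O)(=O)c1ccc(C)cc1 | intermediate
9 | (1R,2S)-2,4-dimethyl-2-(2-oxoethyl)-3-(trifluoromethylsulfonyloxy)cyclohex-3-en-1-yl 4-methylbenzenesulfonate | O=CC[C@]1(C)C(OS(=O)(=O)C(F)(F)F)=C(C)CC[C@H]1OS(=O)(=O)c1ccc(C)cc1 | intermediate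
10 | methyl 4-oxobutanoate | COC(=O)CCC=O | starting material
11 | anti-aldol adduct (open-chain 8-hydroxy-7-formyl methyl ester, 7,8-anti) | COC(=O)C[C@H](C=O)[C@@H](O)C[C@]1(C)C(OS(=O)(=O)C(F)(F)F)=C(C)CC[C@H]1OS(=O)(=O)c1ccc(C)cc1 | intermediate
12 | cis-lactone aldehyde (7,8-cis-4-formyl-γ-butyrolactone) | O=C[C@H]1CC(=O)O[C@H]1C[C@]2(C)C(OS(=O)(=O)C(F)(F)F)=C(C)CC[C@H]2OS(=O)(=O)c2ccc(C)cc2 | intermediate
13 | trans-lactone aldehyde (7,8-trans-4-formyl-γ-butyrolactone, 7αH 8βH) | O=C[C@@H]1CC(=O)O[C@H]1C[C@]2(C)C(OS(=O)(=O)C(F)(F)F)=C(C)CC[C@H]2OS(=O)(=O)c2ccc(C)cc2 | intermediate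
14 | 6-hydroxy-1β-tosyloxy-eudesm-4-en-12,8α-olide (7αH, 8βH, 10β-methyl; C6 epimer mixture, C6 left undefined) | O=C1C[C@H]2C(O)C3=C(C)CC[C@@H](OS(=O)(=O)c4ccc(C)cc4)[C@]3(C)C[C@@H]2O1 | intermediate
15 | 6-oxo-1β-tosyloxy-eudesm-4-en-12,8α-olide (7αH, 8βH, 10β-methyl) | O=C1C[C@H]2C(=O)C3=C(C)CC[C@@H](OS(=O)(=O)c4ccc(C)cc4)[C@]3(C)C[C@@H]2O1 | intermediate
16 | 4α-(4,4,5,5-tetramethyl-1,3,2-dioxaborolan-2-yl)-6-oxo-1β-tosyloxy-5αH-eudesman-12,8α-olide (4β-methyl, trans-decalin) | O=C1C[C@H]2C(=O)[C@H]3[C@](C)(B4OC(C)(C)C(C)(C)O4)CC[C@@H](OS(=O)(=O)c4ccc(C)cc4)[C@]3(C)C[C@@H]2O1 | intermediate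
17 | (1(10)E,4E)-6-oxogermacra-1(10),4-dien-12,8α-olide (7αH, 8βH) | O=C1C[C@H]2C(=O)/C=C(C)/CC/C=C(C)/C[C@@H]2O1 | intermediate
18 | (1(10)E,4E)-6α-hydroxygermacra-1(10),4-dien-12,8α-olide | O=C1C[C@H]2[C@H](O)/C=C(C)/CC/C=C(C)/C[C@@H]2O1 | intermediate
19 | Mannich base: 13-(dimethylamino)-6α-hydroxygermacra-1(10),4-dien-12,8α-olide (C11 epimer mixture) | O=C1C(CN(C)C)[C@H]2[C@H](O)/C=C(C)/CC/C=C(C)/C[C@@H]2O1 | intermediate
20 | ammonium iodide: 13-(trimethylammonio) analogue of 19, iodide salt | O=C1C(C[N+](C)(C)C)[C@H]2[C@H](O)/C=C(C)/CC/C=C(C)/C[C@@H]2O1.[I-] | intermediate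
21 | (1(10)E,4E)-6α-hydroxygermacra-1(10),4,11(13)-trien-12,8α-olide | C=C1C(=O)O[C@H]2C/C(C)=C/CC/C(C)=C/[C@@H](O)[C@H]12 | intermediate
22 | angelic acid ((Z)-2-methylbut-2-enoic acid) | C/C=C(/C)C(=O)O | starting material
23 | angelic 2,4,6-trichlorobenzoic mixed anhydride | C/C=C(/C)C(=O)OC(=O)c1c(Cl)cc(Cl)cc1Cl | intermediate
24 | (1(10)E,4E)-6α-angeloyloxygermacra-1(10),4,11(13)-trien-12,8α-olide | C=C1C(=O)O[C@H]2C/C(C)=C/CC/C(C)=C/[C@@H](OC(=O)/C(C)=C\C)[C@H]12 | intermediate
25 | (1β,10α:4α,5β)-diepoxy-6α-angeloyloxygermacr-11(13)-en-12,8α-olide (1R,4R,5R,6S,7R,8S,10R) | C=C1C(=O)O[C@H]2C[C@@]3(C)O[C@@H]3CC[C@@]3(C)O[C@@H]3[C@@H](OC(=O)/C(C)=C\C)[C@H]12 | target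

**Step count and risks**

Total step count: 15. Longest linear sequence: 15 steps (1 → 25); 3, 10 and 22 enter as commercial building blocks.

Three steps most likely to fail:

Step 11 (the new borylative ring expansion). The tetrasubstituted, hindered enone may borylate slowly, and the β-acyloxy ketone (lactone oxygen on C8) can open under base. Fallback with known chemistry, setting out from 14 and coming back at 17: silylate 14 (TBSCl, imidazole, DMF) to the tert-butyldimethylsilyl ether F1. Hydroborate the tetrasubstituted C4=C5 alkene with BH3·THF (0 °C to rt; cis-addition from the α-face, boron on the less hindered C4) to the 4α-borane F2. Treat this in the same flask with NaOMe/MeOH, the classical Marshall boronate fragmentation, to obtain the (E,E)-dienyl silyl ether F3. Remove the silyl group with Bu4NF to give the dienol as a C6-epimer mixture F4 (its 6α-epimer is 18). Oxidise with Dess–Martin periodinane to rejoin the route at 17.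

Step 12 (C6 configuration). Substrate bias in the ten-membered enone may oppose the catalyst; peripheral hydride attack would give the 6β-alcohol. Fallback from 17, returning at 18: Luche reduction (NaBH4, CeCl3·7H2O, MeOH, −78 °C) under substrate control to the 6β-alcohol F5. Mitsunobu inversion with 4-nitrobenzoic acid, PPh3 and diisopropyl azodicarboxylate gives the 6α-(4-nitrobenzoate) F6. Mild methanolysis (K2CO3, MeOH, 0 °C) then gives 18. If the Luche reduction gives the 6α-alcohol directly, that product is 18.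

Step 15 (facial selectivity of the double epoxidation; 6α-acyloxy-8,12-germacranolides are conformationally mobile). Fallback from 21, returning at 25: hydroxyl-directed epoxidation of the free allylic alcohol (VO(acac)2, t-BuOOH, CH2Cl2, 0 °C) attacks only C4=C5 and delivers oxygen from the face of the C6–OH in the allylic-strain-minimised conformer, giving the 4α,5β-epoxy alcohol F7. mCPBA (1.1 equiv, NaHCO3, 0 °C) then epoxidises the remaining 1(10)-alkene from its outer face to the diepoxy alcohol F8. Esterification with the mixed anhydride 23 (toluene, 75 °C) gives 25.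

Further compounds
F1 | step 11 | 6-(tert-butyldimethylsilyloxy)-1β-tosyloxy-eudesm-4-en-12,8α-olide (C6 epimer mixture) | O=C1C[C@H]2C(O[Si](C)(C)C(C)(C)C)C3=C(C)CC[C@@H](OS(=O)(=O)c4ccc(C)cc4)[C@]3(C)C[C@@H]2O1
F2 | step 11 | 4α-boranyl-6-(tert-butyldimethylsilyloxy)-1β-tosyloxy-5αH-eudesman-12,8α-olide (C6 epimer mixture) | O=C1C[C@H]2C(O[Si](C)(C)C(C)(C)C)[C@H]3[C@](C)([BH2])CC[C@@H](OS(=O)(=O)c4ccc(C)cc4)[C@]3(C)C[C@@H]2O1
F3 | step 11 | (1(10)E,4E)-6-(tert-butyldimethylsilyloxy)germacra-1(10),4-dien-12,8α-olide (C6 epimer mixture) | O=C1C[C@H]2C(O[Si](C)(C)C(C)(C)C)/C=C(C)/CC/C=C(C)/C[C@@H]2O1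
F4 | step 11 | (1(10)E,4E)-6-hydroxygermacra-1(10),4-dien-12,8α-olide (C6 epimer mixture) | O=C1C[C@H]2C(O)/C=C(C)/CC/C=C(C)/C[C@@H]2O1
F5 | step 12 | (1(10)E,4E)-6β-hydroxygermacra-1(10),4-dien-12,8α-olide | O=C1C[C@H]2[C@@H](O)/C=C(C)/CC/C=C(C)/C[C@@H]2O1
F6 | step 12 | (1(10)E,4E)-6α-(4-nitrobenzoyloxy)germacra-1(10),4-dien-12,8α-olide | O=C1C[C@H]2[C@H](OC(=O)c3ccc([N+](=O)[O-])cc3)/C=C(C)/CC/C=C(C)/C[C@@H]2O1
F7 | step 15 | (1(10)E)-4α,5β-epoxy-6α-hydroxygermacra-1(10),11(13)-dien-12,8α-olide | C=C1C(=O)O[C@H]2C/C(C)=C/CC[C@@]3(C)O[C@@H]3[C@@H](O)[C@H]12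
F8 | step 15 | (1β,10α:4α,5β)-diepoxy-6α-hydroxygermacr-11(13)-en-12,8α-olide | C=C1C(=O)O[C@H]2C[C@@]3(C)O[C@@H]3CC[C@@]3(C)O[C@@H]3[C@@H](O)[C@H]12
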